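**Strategy.** The synthesis rests on disconnecting C33–C34. C34 is a ketone carbon bonded to C33 of ring C, and C33 adjoins C25 and C27, so an allyl unit C27–C25=C33 in ring C can serve as nucleophile. In one operation a C27 pinacol boronate adds through C33 to a C34 aldehyde. This forms C33–C34, closes the 13-membered ring (C7, O8, arene, C15, C16, C18, C19, C34, C33, C32), sets C33 and leaves the alkene at C25=C27 for the later peroxide. The precursor is the decahydrofluorene allylboronate joined through the C7 aryl ether to a methoxy lactam whose quaternary C19 carries the aldehyde, unveiled only just before ring closure.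

Key step: step 29

Remark 1: atom numbers C1–N41 follow the target SMILES; β is the face of rings B and C that carries the C37 methyl, α the opposite face.
Remark 2: the sense of the chiral base (step 1) and of the esterase (step 17) is assumed; the mirror-image base, or exchanging the roles of acid and ester in 25, would correct either.
Remark 3: the hemiaminal carbon C16 and the peroxyhemiacetal carbon C21 are taken to settle by equilibration in the configuration of the target.

**Ring A and the tricycle**

Step 1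
Reactants: 1 cis-3,5-dimethylcyclohexanone
Product: 2 silyl enol ether (double bond towards future C6)
Conditions: lithium (S,S)-bis(1-phenylethyl)amide (from the amine and n-BuLi), LiCl, TMSCl, THF, −100 °C
Reagents that add atoms: chlorotrimethylsilane, C[Si](C)(C)Cl
Why: Enantiotopic-proton-selective deprotonation of the meso ketone by a chiral lithium amide with in situ silylation should fix which α-carbon becomes C6, so the two ring methyls (C2, C4) become stereocentres of one enantiomer.

Step 2
Reactants: 2 silyl enol ether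
Product: 3 2-(dimethoxymethyl)-3,5-dimethylcyclohexanone
Conditions: HC(OMe)3, BF3·OEt2, CH2Cl2, −78 °C
Reagents that add atoms: trimethyl orthoformate, COC(OC)OC
Why: Mukaiyama-type addition of the enol ether to the dialkoxycarbenium ion should place the masked formyl carbon C7 regiospecifically on C6, which settles equatorial.

Step 3
Reactants: 3 acetal ketone
Product: 5 4,6-dimethyl-2-[(methoxymethoxy)methyl]cyclohex-1-ene-1-carbaldehyde, via carbinol adduct 4 (not isolated)
Conditions: Bu3SnCH2OCH2OMe, n-BuLi, THF, −78 °C; CeCl3; then 3; then 1 M HCl, THF, 25 °C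
Reagents that add atoms: tributyl[(methoxymethoxy)methyl]stannane, CCCC[Sn](CCCC)(CCCC)COCOC; water, O
Why: 1,2-Addition of the α-alkoxymethyl organocerium to the ketone brings in C31, and acid hydrolysis of the acetal followed by β-elimination of the tertiary alcohol should give the tetrasubstituted enal.

Step 4
Reactants: 5 enal
Product: 7 ring A aldehyde with quaternary C36, via silyl enol ether 6 (not isolated)
Conditions: Me2CuLi (from MeLi and CuI), TMSCl, THF, −78 to −30 °C; then K2CO3, MeOH, 0 °C
Reagents that add atoms: lithium dimethylcuprate, [Li+].C[Cu-]C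
Why: Conjugate addition of the Gilman cuprate should occur axially and trans to the C2 methyl, so the C37 methyl becomes axial and CH2OMOM equatorial at C36, and base equilibration puts the formyl group equatorial at C6.

Step 5
Reactants: 7 ring A aldehyde; 8 2-methylbut-1-en-3-yne
Product: 9 (E)-dienyl carbinol (7α-OH)
Conditions: 8, Cp2Zr(H)Cl, CH2Cl2, 25 °C; Me2Zn, toluene, −65 °C; then 7, 0 °C
Reagents that add atoms: none
Why: Hydrozirconation of the alkyne and zirconium-to-zinc transmetalation give an (E)-dienylzinc that should add to the aldehyde in the Felkin–Anh sense (quaternary C36 anti to the nucleophile), setting C7 as the α-alcohol.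

Step 6
Reactants: 9 dienyl carbinol
Product: 10 TBS ether
Conditions: TBSOTf, 2,6-lutidine, CH2Cl2, −78 °C
Reagents that add atoms: tert-butyldimethylsilyl triflate, CC(C)(C)[Si](C)(C)OS(=O)(=O)C(F)(F)F
Why: Silylation of the secondary allylic alcohol under non-acidic conditions should leave the diene and the MOM ether untouched.

Step 7
Reactants: 10 TBS ether
Product: 11 primary alcohol (C31)
Conditions: Me2BBr, CH2Cl2, −78 °C; then NaHCO3 aq.
Reagents that add atoms: none
Why: Dimethylboron bromide cleaves MOM ethers at low temperature and should spare the TBS ether and the diene.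

Step 8
Reactants: 11 primary alcohol
Product: 12 C31 aldehyde
Conditions: Dess–Martin periodinane, NaHCO3, CH2Cl2, 0 °C
Reagents that add atoms: none
Why: Dess–Martin oxidation of a neopentyl primary alcohol is reliable, and the aldehyde has no α-hydrogen.

Step 9
Reactants: 12 C31 aldehyde
Product: 14 tricyclic aldehyde (C30 formyl), via trienal 13 (not isolated)
Conditions: Ph3P=CHCHO, BHT, toluene, 110 °C
Reagents that add atoms: (triphenylphosphoranylidene)acetaldehyde, O=CC=P(c1ccccc1)(c1ccccc1)c1ccccc1
Why: Wittig olefination with the stabilised ylide gives the (E)-enal, whose intramolecular Diels–Alder reaction with the tethered diene should close rings B and C through the formyl-endo transition state, in which the E-alkene sets C29 trans to C36, the trans-diequatorial tether on ring A and the in-plane α-silyloxy group at C7 set H31 α and H32 β.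

Step 10
Reactants: 14 tricyclic aldehyde
Product: 16 tricyclic alkene with C30 methyl, via tosylhydrazone 15 (not isolated)
Conditions: TsNHNH2, EtOH, 25 °C; then catecholborane, CHCl3, 0 °C; NaOAc·3H2O, 60 °C
Reagents that add atoms: none
Why: Tosylhydrazone formation and hydride reduction with loss of sulfinate and N2 should turn the formyl group into the C30 methyl without touching the trisubstituted alkene.

Step 11
Reactants: 16 tricyclic alkene
Product: 17 tricyclic enone (C27 ketone)
Conditions: Pd(OH)2/C, t-BuOOH, K2CO3, CH2Cl2, 4 °C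
Reagents that add atoms: tert-butyl hydroperoxide, CC(C)(C)OO
Why: Allylic oxidation of a trisubstituted cyclohexene should convert the only allylic methylene, C27, into the enone carbonyl.

Step 12
Reactants: 17 tricyclic enone
Product: 18 enone alcohol (7α-OH)
Conditions: HF·pyridine, pyridine, THF, 0 to 25 °C
Reagents that add atoms: none
Why: Fluoride cleaves the secondary TBS ether, and the enone is inert to it.

Step 13
Reactants: 18 enone alcohol
Product: 19 epoxy ketone alcohol (α-oxirane)
Conditions: 30% H2O2, NaOH, MeOH, 0 °C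
Reagents that add atoms: hydrogen peroxide, OO
Why: In this Weitz–Scheffer epoxidation hydroperoxide should add axially to C33, anti to the axial H32 and guided by the free 7α-hydroxyl, so the oxirane forms on the α face.

**Lactam fragment**

Step 14
Reactants: 20 4-hydroxyphenylacetic acid
Product: 21 benzyl [4-(benzyloxy)phenyl]acetate
Conditions: BnBr, K2CO3, DMF, 60 °C
Reagents that add atoms: benzyl bromide, BrCc1ccccc1
Why: Double O-alkylation of the phenolate and the carboxylate is a standard Williamson reaction.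

Step 15
Reactants: 21 dibenzyl compound
Product: 22 1-[4-(benzyloxy)phenyl]-3-chloropropan-2-one
Conditions: ICH2Cl, MeLi·LiBr, THF, −78 °C; then NH4Cl aq.
Reagents that add atoms: chloroiodomethane, ClCI
Why: Chloromethyllithium adds once to the ester because the tetrahedral adduct persists at −78 °C, which should give the chloromethyl ketone on quenching.

Step 16
Reactants: 22 chloromethyl ketone; 23 dimethyl allylmalonate
Product: 24 dimethyl 2-allyl-2-{3-[4-(benzyloxy)phenyl]-2-oxopropyl}malonate
Conditions: 23, NaH (1.0 equiv), THF–DMF, 0 °C; then 22, NaI, 25 °C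
Reagents that add atoms: none
Why: SN2 alkylation of the soft malonate anion by the α-halo ketone forms C18–C19 and the prochiral quaternary centre.

Step 17
Reactants: 24 diester
Product: 25 malonic half ester (C19 as in target)
Conditions: pig liver esterase, pH 7.5 phosphate buffer, 10% DMSO, 30 °C (pH-stat, NaOH)
Reagents that add atoms: water, O
Why: Enzymatic desymmetrisation hydrolyses one enantiotopic methyl ester of the disubstituted malonate and so should set C19.

Step 18
Reactants: 25 half ester
Product: 28 methoxy lactam ester (C16 epimers), via acid chloride 26 (not isolated), via hydroxy lactam 27 (not isolated)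
Conditions: (COCl)2, DMF (cat.), CH2Cl2, 0 °C; NH3, dioxane, 0 °C; then MeOH, CSA, 25 °C
Reagents that add atoms: ammonia, N; methanol, CO
Why: The primary amide closes onto the γ-ketone to the hydroxy lactam, and acid-catalysed exchange through the N-acyliminium ion gives the N,O-acetal, which is carried as both C16 epimers.

Step 19
Reactants: 28 methoxy lactam ester
Product: 29 hydroxymethyl lactam
Conditions: LiBH4, THF, 0 to 25 °C
Reagents that add atoms: none
Why: Lithium borohydride reduces the methyl ester to the C34 alcohol and leaves the lactam and the N,O-acetal.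

Step 20
Reactants: 29 hydroxymethyl lactam
Product: 30 TBDPS ether
Conditions: TBDPSCl, imidazole, DMF, 25 °C
Reagents that add atoms: tert-butylchlorodiphenylsilane, CC(C)(C)[Si](Cl)(c1ccccc1)c1ccccc1
Why: Silylation of the neopentyl primary alcohol gives an ether that survives acid methanol, hydrogenolysis and Mitsunobu conditions.

Step 21
Reactants: 30 TBDPS ether
Product: 32 dimethyl acetal (C16 as in target), via aldehyde 31 (not isolated)
Conditions: OsO4 (cat.), NaIO4, 2,6-lutidine, dioxane–H2O, 25 °C; then HC(OMe)3, PPTS, MeOH, 25 °C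
Reagents that add atoms: trimethyl orthoformate, COC(OC)OC; methanol, CO
Why: Lemieux–Johnson cleavage of the allyl group gives the C21 aldehyde, which is acetalised under conditions that also equilibrate the N,O-acetal, so the C16 epimer drawn is isolated and the other is returned to the same conditions.

Step 22
Reactants: 32 benzyl ether
Product: 33 phenol lactam fragment
Conditions: H2 (1 atm), Pd/C, EtOAc, 25 °C
Reagents that add atoms: none
Why: Hydrogenolysis removes the benzyl group and should leave the acetals and the silyl ether.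

**Union, key step and endgame**

Step 23
Reactants: 19 epoxy ketone alcohol; 33 phenol lactam fragment
Product: 34 aryl ether (7β-O-aryl)
Conditions: PPh3, DIAD, toluene, 0 to 45 °C
Reagents that add atoms: none
Why: Mitsunobu etherification displaces the activated 7α-oxygen by the phenol with inversion, which gives the β-configured C7–O8 bond of the target.

Step 24
Reactants: 34 aryl ether
Product: 35 allylic alcohol (33α-OH, C25=C27)
Conditions: N2H4·H2O, AcOH, MeOH, 0 to 25 °C
Reagents that add atoms: none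
Why: Wharton transposition of the epoxy ketone places the hydroxyl on C33 with the α configuration of the oxirane and moves the alkene to C25=C27.

Step 25
Reactants: 35 allylic alcohol
Product: 36 methyl carbonate
Conditions: ClCO2Me, pyridine, DMAP, CH2Cl2, 0 °C
Reagents that add atoms: methyl chloroformate, COC(=O)Cl
Why: Acylation of the only free alcohol gives the leaving group for the allylic borylation.

Step 26
Reactants: 36 methyl carbonate
Product: 37 primary alcohol (C34–OH)
Conditions: TBAF, AcOH, THF, 25 °C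
Reagents that add atoms: none
Why: Buffered fluoride removes the TBDPS group and should spare the carbonate and both acetals.

Step 27
Reactants: 37 primary alcohol; 38 bis(pinacolato)diboron
Product: 39 C27 β-pinacol boronate (C33=C25)
Conditions: CuCl, Xantphos, KOtBu (each cat.), 38, THF, 25 °C
Reagents that add atoms: none
Why: Copper-catalysed γ-selective (SN2′) borylation of allylic carbonates is anti, so the α-carbonate on C33 should deliver boron to the β face of C27, trans to the C30 methyl.

Step 28
Reactants: 39 boronate alcohol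
Product: 40 allylboronate aldehyde (precursor)
Conditions: SO3·pyridine, DMSO, iPr2NEt, CH2Cl2, 0 °C; filtered cold and used at once
Reagents that add atoms: none
Why: Parikh–Doering oxidation of the neopentyl alcohol uses no reagent that attacks the C–B bond, and it frees the aldehyde only when the boronate is in place.

Step 29
Reactants: 40 allylboronate aldehyde
Product: 42 macrocyclic homoallylic alcohol, via borate ester 41 (not isolated)
Conditions: toluene (1 mM), 4 Å molecular sieves, 70 °C; then pH 7 buffer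
Reagents that add atoms: none
Why: The aldehyde oxygen binds the boron on C27 and C33 attacks C34 through a closed six-membered chair-like transition state, so the allyl unit reacts only at its γ-carbon and the double bond moves to C25=C27. The closest known reaction is the γ-selective, stereospecific allylboration of aldehydes by cyclic secondary allylboronates, here in intramolecular form. The 13-membered ring closes by 13-exo-trig attack of C33 on the formyl carbon, favoured by high dilution and by the slow bimolecular reaction of a hindered pinacol boronate with a neopentyl aldehyde. C33 is set by the boron-bearing β face of C27 (suprafacial transfer), fixed in step 27, while C34 is set by the chair but is erased in step 30. Selectivity for the aldehyde over the acetal, the N,O-acetal, the lactam carbonyl and the aryl ether follows from the absence of any Lewis acid or base.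

Step 30
Reactants: 42 macrocyclic alcohol
Product: 43 macrocyclic β,γ-unsaturated ketone
Conditions: Dess–Martin periodinane, NaHCO3, CH2Cl2, 0 °C
Reagents that add atoms: none
Why: Buffered Dess–Martin oxidation gives the C34 ketone without enolising C33, so the alkene stays out of conjugation.

Step 31
Reactants: 43 macrocyclic ketone
Product: 44 keto aldehyde hemiaminal
Conditions: 1 M HCl, THF, 0 to 25 °C
Reagents that add atoms: water, O
Why: Mild aqueous acid hydrolyses the dimethyl acetal to the C21 aldehyde and the N,O-acetal to the C16 hemiaminal, which equilibrates to the ring-compatible configuration.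

Step 32
Reactants: 44 keto aldehyde
Product: 46 peroxyhemiacetal with C27=C29 alkene, via hydroperoxide 45 (not isolated)
Conditions: O2, tetraphenylporphyrin (cat.), white LED, CH2Cl2, −30 °C
Reagents that add atoms: dioxygen, O=O
Why: In the Schenck ene reaction singlet oxygen should bond to C25 on the β face while abstracting the axial β-hydrogen on C29, and the tertiary hydroperoxide then adds to the C21 aldehyde to close the eight-membered peroxyhemiacetal.

Step 33
Reactants: 46 peroxyhemiacetal alkene
Product: 48 CNP0533733.1, via bromohydrin 47 (not isolated)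
Conditions: N-bromosuccinimide, THF–H2O, 0 °C; then Ag2O, THF, 25 °C
Reagents that add atoms: water, O
Why: The bromonium ion should form on the less hindered α face and open trans-diaxially (Fürst–Plattner) by water at the tertiary C29, so silver-assisted closure of the 27α-bromo-29β-ol gives the β-epoxide, cis to the peroxide.

**Compound list**

1 | cis-3,5-dimethylcyclohexanone (meso) | O=C1C[C@@H](C)C[C@@H](C)C1 | starting material
2 | trimethylsilyl enol ether of 1, double bond towards future C6 (C2, C4 as in target) | C[C@@H]1C[C@H](C)C=C(O[Si](C)(C)C)C1 | intermediate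
3 | 2-(dimethoxymethyl)-3,5-dimethylcyclohexanone, all substituents equatorial | C[C@@H]1C[C@H](C)[C@@H](C(OC)OC)C(=O)C1 | intermediate
4 | 2-(dimethoxymethyl)-1-[(methoxymethoxy)methyl]-3,5-dimethylcyclohexan-1-ol (carbinol epimers) | C[C@@H]1C[C@H](C)[C@@H](C(OC)OC)C(O)(COCOC)C1 | intermediate
5 | 4,6-dimethyl-2-[(methoxymethoxy)methyl]cyclohex-1-ene-1-carbaldehyde | C[C@@H]1C[C@H](C)C(C=O)=C(COCOC)C1 | intermediate
6 | trimethylsilyl enol ether of 7 | C[C@@H]1C[C@H](C)C(=CO[Si](C)(C)C)[C@](C)(COCOC)C1 | intermediate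
7 | 2-[(methoxymethoxy)methyl]-2,4,6-trimethylcyclohexane-1-carbaldehyde; C37 methyl axial, formyl, CH2OMOM and the C2 and C4 methyls equatorial | C[C@@H]1C[C@H](C)[C@@H](C=O)[C@](C)(COCOC)C1 | intermediate
8 | 2-methylbut-1-en-3-yne | CC(=C)C#C | starting material
9 | (E)-dienyl carbinol: ring A bearing C7 α-hydroxyl with the 3-methylbuta-1,3-dienyl group | C[C@@H]1C[C@H](C)[C@@H]([C@H](O)/C=C/C(C)=C)[C@](C)(COCOC)C1 | intermediate
10 | TBS ether of 9 | C[C@@H]1C[C@H](C)[C@@H]([C@H](O[Si](C)(C)C(C)(C)C)/C=C/C(C)=C)[C@](C)(COCOC)C1 | intermediate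
11 | C31 primary alcohol | C[C@@H]1C[C@H](C)[C@@H]([C@H](O[Si](C)(C)C(C)(C)C)/C=C/C(C)=C)[C@](C)(CO)C1 | intermediate
12 | C31 aldehyde | C[C@@H]1C[C@H](C)[C@@H]([C@H](O[Si](C)(C)C(C)(C)C)/C=C/C(C)=C)[C@](C)(C=O)C1 | intermediate
13 | (E)-enal trienal | C[C@@H]1C[C@H](C)[C@@H]([C@H](O[Si](C)(C)C(C)(C)C)/C=C/C(C)=C)[C@](C)(/C=C/C=O)C1 | intermediate
14 | tricyclic aldehyde: 7α-OTBS, H31 α, H32 β, C30 formyl α on C29, alkene C33=C25 | C[C@@H]1C[C@H](C)[C@H]2[C@H](O[Si](C)(C)C(C)(C)C)[C@@H]3C=C(C)C[C@H](C=O)[C@H]3[C@]2(C)C1 | intermediate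
15 | tosylhydrazone of 14 | C[C@@H]1C[C@H](C)[C@H]2[C@H](O[Si](C)(C)C(C)(C)C)[C@@H]3C=C(C)C[C@H](/C=N/NS(=O)(=O)c4ccc(C)cc4)[C@H]3[C@]2(C)C1 | intermediate
16 | tricyclic alkene with C30 methyl | C[C@@H]1C[C@H](C)[C@H]2[C@H](O[Si](C)(C)C(C)(C)C)[C@@H]3C=C(C)C[C@H](C)[C@H]3[C@]2(C)C1 | intermediate
17 | tricyclic enone (C27 ketone, C25=C33) | C[C@@H]1C[C@H](C)[C@H]2[C@H](O[Si](C)(C)C(C)(C)C)[C@@H]3C=C(C)C(=O)[C@H](C)[C@H]3[C@]2(C)C1 | intermediate
18 | enone alcohol (7α-OH) | C[C@@H]1C[C@H](C)[C@H]2[C@H](O)[C@@H]3C=C(C)C(=O)[C@H](C)[C@H]3[C@]2(C)C1 | intermediate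
19 | epoxy ketone alcohol (α-oxirane C25–C33, 7α-OH) | C[C@@H]1C[C@H](C)[C@H]2[C@H](O)[C@@H]3[C@@H]4O[C@]4(C)C(=O)[C@H](C)[C@H]3[C@]2(C)C1 | intermediate
20 | 4-hydroxyphenylacetic acid | OC(=O)Cc1ccc(O)cc1 | starting material
21 | benzyl [4-(benzyloxy)phenyl]acetate | O=C(Cc1ccc(OCc2ccccc2)cc1)OCc1ccccc1 | intermediate
22 | 1-[4-(benzyloxy)phenyl]-3-chloropropan-2-one | ClCC(=O)Cc1ccc(OCc2ccccc2)cc1 | intermediate
23 | dimethyl allylmalonate | COC(=O)C(CC=C)C(=O)OC | starting material
24 | dimethyl 2-allyl-2-{3-[4-(benzyloxy)phenyl]-2-oxopropyl}malonate | COC(=O)C(CC=C)(CC(=O)Cc1ccc(OCc2ccccc2)cc1)C(=O)OC | intermediate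
25 | malonic half ester, C19 as in target (acid = future C39) | COC(=O)[C@](CC=C)(CC(=O)Cc1ccc(OCc2ccccc2)cc1)C(O)=O | intermediate
26 | acid chloride of 25 | COC(=O)[C@](CC=C)(CC(=O)Cc1ccc(OCc2ccccc2)cc1)C(Cl)=O | intermediate
27 | 5-hydroxy lactam ester (C16 epimers) | OC1(Cc2ccc(OCc3ccccc3)cc2)C[C@@](CC=C)(C(=O)OC)C(=O)N1 | intermediate
28 | 5-methoxy lactam ester (C16 epimers) | C(c1ccccc1)Oc1ccc(cc1)CC1(OC)C[C@@](CC=C)(C(=O)OC)C(=O)N1 | intermediate
29 | hydroxymethyl lactam (C16 epimers) | C(c1ccccc1)Oc1ccc(cc1)CC1(OC)C[C@@](CC=C)(CO)C(=O)N1 | intermediate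
30 | TBDPS ether (C16 epimers) | C(c1ccccc1)Oc1ccc(cc1)CC1(OC)C[C@@](CC=C)(CO[Si](c2ccccc2)(c2ccccc2)C(C)(C)C)C(=O)N1 | intermediate
31 | C21 aldehyde (C16 epimers) | C(c1ccccc1)Oc1ccc(cc1)CC1(OC)C[C@@](CC=O)(CO[Si](c2ccccc2)(c2ccccc2)C(C)(C)C)C(=O)N1 | intermediate
32 | benzyl ether of the lactam fragment: C21 dimethyl acetal, C16 and C19 as in target | C(c1ccccc1)Oc1ccc(cc1)C[C@]1(OC)C[C@@](CC(OC)OC)(CO[Si](c2ccccc2)(c2ccccc2)C(C)(C)C)C(=O)N1 | intermediate
33 | phenol lactam fragment | Oc1ccc(cc1)C[C@]1(OC)C[C@@](CC(OC)OC)(CO[Si](c2ccccc2)(c2ccccc2)C(C)(C)C)C(=O)N1 | intermediate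
34 | 7β-aryl ether of the epoxy ketone | C[C@@H]1C[C@H](C)[C@H]2[C@@H](Oc3ccc(cc3)C[C@]3(OC)C[C@@](CC(OC)OC)(CO[Si](c4ccccc4)(c4ccccc4)C(C)(C)C)C(=O)N3)[C@@H]3[C@@H]4O[C@]4(C)C(=O)[C@H](C)[C@H]3[C@]2(C)C1 | intermediate
35 | allylic alcohol (33α-OH, C25=C27) | C[C@@H]1C[C@H](C)[C@H]2[C@@H](Oc3ccc(cc3)C[C@]3(OC)C[C@@](CC(OC)OC)(CO[Si](c4ccccc4)(c4ccccc4)C(C)(C)C)C(=O)N3)[C@@H]3[C@H](O)C(C)=C[C@H](C)[C@H]3[C@]2(C)C1 | intermediate
36 | 33α methyl carbonate | C[C@@H]1C[C@H](C)[C@H]2[C@@H](Oc3ccc(cc3)C[C@]3(OC)C[C@@](CC(OC)OC)(CO[Si](c4ccccc4)(c4ccccc4)C(C)(C)C)C(=O)N3)[C@@H]3[C@H](OC(=O)OC)C(C)=C[C@H](C)[C@H]3[C@]2(C)C1 | intermediate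
37 | carbonate with free C34 primary alcohol | C[C@@H]1C[C@H](C)[C@H]2[C@@H](Oc3ccc(cc3)C[C@]3(OC)C[C@@](CC(OC)OC)(CO)C(=O)N3)[C@@H]3[C@H](OC(=O)OC)C(C)=C[C@H](C)[C@H]3[C@]2(C)C1 | intermediate
38 | bis(pinacolato)diboron | CC1(C)OB(OC1(C)C)B1OC(C)(C)C(C)(C)O1 | starting material
39 | C27 β-pinacol boronate, C33=C25, C34 alcohol | C[C@@H]1C[C@H](C)[C@H]2[C@@H](Oc3ccc(cc3)C[C@]3(OC)C[C@@](CC(OC)OC)(CO)C(=O)N3)[C@@H]3C=C(C)[C@@H](B4OC(C)(C)C(C)(C)O4)[C@H](C)[C@H]3[C@]2(C)C1 | intermediate
40 | ring C allylboronate tethered to the C19 formyl lactam (key-step precursor) | C[C@@H]1C[C@H](C)[C@H]2[C@@H](Oc3ccc(cc3)C[C@]3(OC)C[C@@](CC(OC)OC)(C=O)C(=O)N3)[C@@H]3C=C(C)[C@@H](B4OC(C)(C)C(C)(C)O4)[C@H](C)[C@H]3[C@]2(C)C1 | intermediate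
41 | macrocyclic O-pinacolboryl homoallylic alkoxide | C[C@@H]1C[C@H](C)[C@H]2[C@H]3Oc4ccc(cc4)C[C@]4(OC)C[C@](CC(OC)OC)(C(=O)N4)[C@@H](OB6OC(C)(C)C(C)(C)O6)[C@H]5C(C)=C[C@H](C)[C@H]([C@H]35)[C@]2(C)C1 | intermediate
42 | macrocyclic homoallylic alcohol (C34 carbinol, configuration of no consequence) | C[C@@H]1C[C@H](C)[C@H]2[C@H]3Oc4ccc(cc4)C[C@]4(OC)C[C@](CC(OC)OC)(C(=O)N4)[C@@H](O)[C@H]5C(C)=C[C@H](C)[C@H]([C@H]35)[C@]2(C)C1 | intermediate
43 | macrocyclic β,γ-unsaturated C34 ketone | C[C@@H]1C[C@H](C)[C@H]2[C@H]3Oc4ccc(cc4)C[C@]4(OC)C[C@](CC(OC)OC)(C(=O)N4)C(=O)[C@H]5C(C)=C[C@H](C)[C@H]([C@H]35)[C@]2(C)C1 | intermediate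
44 | keto aldehyde hemiaminal | C[C@@H]1C[C@H](C)[C@H]2[C@H]3Oc4ccc(cc4)C[C@]4(O)C[C@](CC=O)(C(=O)N4)C(=O)[C@H]5C(C)=C[C@H](C)[C@H]([C@H]35)[C@]2(C)C1 | intermediate
45 | 25β-hydroperoxide with C27=C29 alkene | C[C@@H]1C[C@H](C)[C@H]2[C@H]3Oc4ccc(cc4)C[C@]4(O)C[C@](CC=O)(C(=O)N4)C(=O)[C@H]5[C@@](C)(OO)C=C(C)[C@H]([C@H]35)[C@]2(C)C1 | intermediate
46 | peroxyhemiacetal with C27=C29 alkene | C[C@@H]1C[C@H](C)[C@H]2[C@H]3Oc4ccc(cc4)C[C@]4(O)C[C@]5(C[C@H](O)OO[C@@]6(C)C=C(C)[C@H]([C@H]3[C@H]6C5=O)[C@]2(C)C1)C(=O)N4 | intermediate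
47 | bromohydrin (27α-Br, 29β-OH) | C[C@@H]1C[C@H](C)[C@H]2[C@H]3Oc4ccc(cc4)C[C@]4(O)C[C@]5(C[C@H](O)OO[C@@]6(C)[C@H](Br)[C@@](C)(O)[C@H]([C@H]3[C@H]6C5=O)[C@]2(C)C1)C(=O)N4 | intermediate
48 | CNP0533733.1 | C[C@@H]1C[C@H](C)[C@H]2[C@H]3Oc4ccc(cc4)C[C@]4(O)C[C@]5(C[C@H](O)OO[C@@]6(C)[C@H]7O[C@@]7(C)[C@H]([C@H]3[C@H]6C5=O)[C@]2(C)C1)C(=O)N4 | target

**Step count.** Total: 33 steps. Longest linear sequence: 24 steps (steps 1–13, then 23–33).

**Steps most likely to fail**

Step 29. What may go wrong: the strained 13-membered transition state may be reached too slowly, so that intermolecular allylboration to oligomers and protodeboronation take over. The fallback forms C33–C34 between separate fragments and closes the ring at the aryl ether instead. It sets out from 19, 33 and 38. Wharton transposition of 19 (N2H4·H2O, AcOH, MeOH) should give the tricyclic 7α,33α-diol F1. 1,1′-Carbonyldiimidazole converts it to the six-membered cyclic carbonate F2, which spans the two α-oxygens. CuCl, Xantphos, KOtBu and 38 open the allylic C33–O bond in the anti SN2′ sense with loss of CO2, to give the tricyclic C27 β-boronate F3 with a free 7α-hydroxyl. In parallel, 33 is desilylated (TBAF, AcOH) to the phenol primary alcohol F4 and oxidised (SO3·pyridine, DMSO, Et3N) to the phenol aldehyde F5. F3 and F5 in concentrated toluene at 60 °C react through the same closed transition state to the seco triol F6. Mitsunobu macrocyclisation (PPh3, DIAD, high dilution) should engage only the C7 alcohol, because the C34 carbinol lies between a quaternary and a tertiary carbon. It forms the C7–O8 bond with inversion and returns to the route at 42.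

Step 32. What may go wrong: singlet oxygen may attack the α face or abstract a hydrogen of the C26 methyl, giving regioisomeric or epimeric hydroperoxides. The fallback installs the peroxide by ionic chemistry and sets out from 43. Dimethyldioxirane should epoxidise C25=C27 from the less hindered α face to the 25α,27α-epoxide F7. Ethereal H2O2 with catalytic MoO2(acac)2 opens it at the tertiary C25 with inversion to the 25β-hydroperoxy-27α-ol F8. PPTS in dry CH2Cl2 lets the hydroperoxide exchange with the C21 dimethyl acetal to the cyclic methyl peroxyacetal F9. Martin sulfurane removes the axial 27α-hydroxyl together with the anti-periplanar β-hydrogen on C29 to give the alkene peroxyacetal F10. Hydrolysis with 1 M HCl in THF converts both methoxy groups and comes back to the route at 46.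

Step 23. What may go wrong: the hindered alkoxyphosphonium ion at C7 may lose a proton from C32 and eliminate faster than the phenol attacks from the β face. The fallback separates activation from displacement and sets out from 19 and 33. Chloromethanesulfonyl chloride and pyridine convert 19 to the 7α-chloromethanesulfonate F11. The caesium phenolate of 33 (Cs2CO3, 18-crown-6, toluene, 50 °C) displaces it with inversion and comes back to the route at 34.

**Further compounds**

F1 | step 29 | tricyclic 7α,33α-diol | C[C@@H]1C[C@H](C)[C@H]2[C@H](O)[C@@H]3[C@H](O)C(C)=C[C@H](C)[C@H]3[C@]2(C)C1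
F2 | step 29 | six-membered cyclic carbonate of F1 | C[C@@H]1C[C@H](C)[C@H]2[C@@H]3OC(=O)O[C@@H]4C(C)=C[C@H](C)[C@H]([C@H]34)[C@]2(C)C1
F3 | step 29 | tricyclic C27 β-pinacol boronate with free 7α-hydroxyl | C[C@@H]1C[C@H](C)[C@H]2[C@H](O)[C@@H]3C=C(C)[C@@H](B4OC(C)(C)C(C)(C)O4)[C@H](C)[C@H]3[C@]2(C)C1
F4 | step 29 | phenol primary alcohol of the lactam fragment | Oc1ccc(cc1)C[C@]1(OC)C[C@@](CC(OC)OC)(CO)C(=O)N1
F5 | step 29 | phenol aldehyde of the lactam fragment | Oc1ccc(cc1)C[C@]1(OC)C[C@@](CC(OC)OC)(C=O)C(=O)N1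
F6 | step 29 | seco triol with C33–C34 formed | C[C@@H]1C[C@H](C)[C@H]2[C@H](O)[C@@H]3[C@@H]([C@H](O)[C@]4(CC(OC)OC)C[C@@](OC)(Cc5ccc(O)cc5)NC4=O)C(C)=C[C@H](C)[C@H]3[C@]2(C)C1
F7 | step 32 | 25α,27α-epoxide of 43 | C[C@@H]1C[C@H](C)[C@H]2[C@H]3Oc4ccc(cc4)C[C@]4(OC)C[C@](CC(OC)OC)(C(=O)N4)C(=O)[C@H]5[C@]6(C)O[C@@H]6[C@H](C)[C@H]([C@H]35)[C@]2(C)C1
F8 | step 32 | 25β-hydroperoxy-27α-ol | C[C@@H]1C[C@H](C)[C@H]2[C@H]3Oc4ccc(cc4)C[C@]4(OC)C[C@](CC(OC)OC)(C(=O)N4)C(=O)[C@H]5[C@@](C)(OO)[C@H](O)[C@H](C)[C@H]([C@H]35)[C@]2(C)C1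
F9 | step 32 | cyclic methyl peroxyacetal 27α-ol | C[C@@H]1C[C@H](C)[C@H]2[C@H]3Oc4ccc(cc4)C[C@]4(OC)C[C@]5(CC(OC)OO[C@@]6(C)[C@H](O)[C@H](C)[C@H]([C@H]3[C@H]6C5=O)[C@]2(C)C1)C(=O)N4
F10 | step 32 | cyclic methyl peroxyacetal with C27=C29 alkene | C[C@@H]1C[C@H](C)[C@H]2[C@H]3Oc4ccc(cc4)C[C@]4(OC)C[C@]5(CC(OC)OO[C@@]6(C)C=C(C)[C@H]([C@H]3[C@H]6C5=O)[C@]2(C)C1)C(=O)N4
F11 | step 23 | 7α-chloromethanesulfonate of 19 | C[C@@H]1C[C@H](C)[C@H]2[C@H](OS(=O)(=O)CCl)[C@@H]3[C@@H]4O[C@]4(C)C(=O)[C@H](C)[C@H]3[C@]2(C)C1
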